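**Retrosynthetic overview**

1. The pyrrole ring (N1–C2–C3–C4–C5) of target 24 carries substituents only at C2 (the 16-methylheptadecanoyl group) and C5 (CH2OH); C3 and C4 are adjacent unsubstituted CH atoms, so the C3–C4 bond is traced back to two vinyl groups.
2. 24 comes from the N-tosyl-3-pyrroline 20 by carbinol oxidation, base-induced loss of toluenesulfinate with tautomerisation, and desilylation.
3. 20 comes from the N-tosyl bis-allylic amine 19 by ring-closing metathesis; this five-membered ring is the only ring formed in the route.
4. 19 comes from sulfonamide 13 and the branched allylic carbonate 16 by a rhodium-catalysed, regioretentive allylic amination; 13 comes from vinyl epoxide 8 and tosyl isocyanate, 8 from 16-methylheptadecanal and an allyl sulfonium ylide, and 16 from 3-butene-1,2-diol.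

Key step: step 12

Remark: the target has no stereocentre and every stereocentre made on the way (compounds 8 to 22) is erased by oxidation and aromatisation, so all chiral intermediates are carried as racemic diastereomer mixtures and their SMILES carry no stereo descriptors.

**Route**

Step 1
Reactants: 1 16-methylheptadecanoic acid
Product: 2 16-methylheptadecan-1-ol
Conditions: LiAlH4, THF, 0 °C to reflux; aqueous NaOH work-up
Reagents that add atoms: none
Why: Hydride reduction of a carboxylic acid by LiAlH4 runs through the aluminium carboxylate to the primary alkoxide, and the saturated iso-branched chain offers no other reducible group; no stereocentre is formed.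

Step 2
Reactants: 2 16-methylheptadecan-1-ol
Product: 3 16-methylheptadecanal
Conditions: TEMPO (cat.), PhI(OAc)2, CH2Cl2, rt
Reagents that add atoms: none
Why: TEMPO-catalysed oxoammonium oxidation with PhI(OAc)2 as terminal oxidant should stop at the aldehyde under anhydrous conditions, since no hydrate is available for further oxidation; no stereocentre is formed.

Step 3
Reactants: 4 allyl bromide; 5 tetrahydrothiophene
Product: 6 1-allyltetrahydrothiophenium bromide
Conditions: acetone, rt
Reagents that add atoms: none
Why: SN2 S-alkylation of the nucleophilic cyclic sulfide by the reactive allylic bromide should give the sulfonium salt, which separates from acetone; no stereocentre is formed.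

Step 4
Reactants: 3 16-methylheptadecanal; 6 1-allyltetrahydrothiophenium bromide
Product: 8 2-ethenyl-3-(15-methylhexadecyl)oxirane (racemic cis/trans mixture), via allyl sulfonium ylide 7 (not isolated)
Conditions: s-BuLi, THF, −78 °C; then 3, −78 °C to rt
Reagents that add atoms: none
Why: Corey–Chaykovsky epoxidation, in which the allyl sulfonium ylide adds through its α-carbon to the aldehyde and the betaine closes with loss of tetrahydrothiophene, the low temperature favouring carbonyl addition over enolisation; the two new oxirane stereocentres form without control, which is acceptable because both are destroyed later.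

Step 5
Reactants: 8 2-ethenyl-3-(15-methylhexadecyl)oxirane; 9 p-toluenesulfonyl isocyanate
Product: 10 4-ethenyl-5-(15-methylhexadecyl)-3-(4-methylbenzenesulfonyl)-1,3-oxazolidin-2-one (diastereomer mixture)
Conditions: Pd2(dba)3·CHCl3 (cat.), P(O-i-Pr)3, THF, rt
Reagents that add atoms: none
Why: Palladium-catalysed formal [3+2] cycloaddition of a vinyl epoxide with an isocyanate (Tsuji–Trost-type ionisation), in which zerovalent palladium opens the epoxide to a π-allyl alkoxide, the alkoxide adds to the isocyanate and the tethered N-tosylcarbamate anion closes the five-membered ring at the proximal allyl terminus, so nitrogen is fixed on the vinyl-bearing carbon; C5 keeps the epoxide configuration and C4 equilibrates through the π-allyl complex, the resulting mixture being of no consequence.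

Step 6
Reactants: 10 4-ethenyl-5-(15-methylhexadecyl)-3-(4-methylbenzenesulfonyl)-1,3-oxazolidin-2-one
Product: 12 N-(4-hydroxy-19-methylicos-1-en-3-yl)-4-methylbenzenesulfonamide (diastereomer mixture), via O-methyl carbonate 11 (not isolated)
Conditions: K2CO3 (cat.), MeOH, rt
Reagents that add atoms: none
Why: Methanolysis of an N-sulfonyl cyclic carbamate, in which methoxide attacks the activated carbonyl, the sulfonamide anion leaves in preference to the alkoxide to give the O-methyl carbonate, and a second transesterification releases the alcohol and dimethyl carbonate without touching either stereocentre.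

Step 7
Reactants: 12 N-(4-hydroxy-19-methylicos-1-en-3-yl)-4-methylbenzenesulfonamide
Product: 13 4-methyl-N-{19-methyl-4-[(triethylsilyl)oxy]icos-1-en-3-yl}benzenesulfonamide
Conditions: TESCl, imidazole, DMAP (cat.), DMF, rt
Reagents that add atoms: chlorotriethylsilane (TESCl), CC[Si](Cl)(CC)CC
Why: Imidazole-mediated O-silylation of the secondary alcohol, the far less nucleophilic sulfonamide N–H staying free, masks the hydroxyl for the base-mediated coupling; no stereocentre is formed.

Step 8
Reactants: 14 3-butene-1,2-diol
Product: 15 1-{[tert-butyl(diphenyl)silyl]oxy}but-3-en-2-ol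
Conditions: TBDPSCl, imidazole, CH2Cl2, 0 °C
Reagents that add atoms: tert-butylchlorodiphenylsilane (TBDPSCl), CC(C)(C)[Si](Cl)(c1ccccc1)c1ccccc1
Why: Sterically controlled silylation, in which the bulky chlorosilane reacts at the primary hydroxyl of the 1,2-diol, the TBDPS group being chosen because it survives the later acidic removal of the triethylsilyl group; no stereocentre is formed.

Step 9
Reactants: 15 1-{[tert-butyl(diphenyl)silyl]oxy}but-3-en-2-ol
Product: 16 1-{[tert-butyl(diphenyl)silyl]oxy}but-3-en-2-yl methyl carbonate
Conditions: ClCO2Me, pyridine, DMAP (cat.), CH2Cl2, 0 °C to rt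
Reagents that add atoms: methyl chloroformate, COC(=O)Cl
Why: Acylation of the secondary allylic alcohol with a chloroformate under pyridine/DMAP catalysis gives the branched allylic carbonate that serves as leaving group for rhodium; the existing stereocentre is untouched.

Step 10
Reactants: 13 4-methyl-N-{19-methyl-4-[(triethylsilyl)oxy]icos-1-en-3-yl}benzenesulfonamide; 16 1-{[tert-butyl(diphenyl)silyl]oxy}but-3-en-2-yl methyl carbonate
Product: 18 N-(1-{[tert-butyl(diphenyl)silyl]oxy}but-3-en-2-yl)-4-methyl-N-{19-methyl-4-[(triethylsilyl)oxy]icos-1-en-3-yl}benzenesulfonamide (diastereomer mixture), via lithium sulfonamide 17 (not isolated)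
Conditions: LiN(SiMe3)2, THF, −10 °C; then RhCl(PPh3)3 (cat.), P(OMe)3, 16, THF, 30 °C
Reagents that add atoms: none
Why: Rhodium-catalysed regioretentive allylic amination, in which the phosphite-modified monovalent rhodium catalyst ionises the secondary carbonate to a slowly isomerising enyl (σ plus π) complex that the lithium sulfonamide substitutes at the carbon that carried the leaving group, giving the branched N-allyl product with net retention; both partners are racemic, so the new N–C stereocentre arises as a diastereomer mixture of no consequence.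

Step 11
Reactants: 18 bis-silylated bis-allylic sulfonamide
Product: 19 N-(1-{[tert-butyl(diphenyl)silyl]oxy}but-3-en-2-yl)-N-(4-hydroxy-19-methylicos-1-en-3-yl)-4-methylbenzenesulfonamide (diastereomer mixture)
Conditions: PPTS, MeOH/CH2Cl2 (1:1), rt
Reagents that add atoms: none
Why: Acid-catalysed methanolysis of silyl ethers is governed by the bulk at silicon, so PPTS in methanol should remove the triethylsilyl group while the TBDPS ether, the sulfonamide and both vinyl groups stay intact; no stereocentre is changed.

Step 12
Reactants: 19 N-tosyl bis-allylic amine with free carbinol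
Product: 20 1-[5-({[tert-butyl(diphenyl)silyl]oxy}methyl)-1-(4-methylbenzenesulfonyl)-2,5-dihydro-1H-pyrrol-2-yl]-16-methylheptadecan-1-ol (diastereomer mixture)
Conditions: second-generation Grubbs catalyst RuCl2(=CHPh)(H2IMes)(PCy3) (5 mol %), CH2Cl2 (0.01 M), 40 °C
Reagents that add atoms: none
Why: Ring-closing olefin metathesis: the ruthenium benzylidene exchanges onto one terminal vinyl group, the new alkylidene undergoes intramolecular [2+2] cycloaddition with the second vinyl group, and the ruthenacyclobutane cycloreverts to the cyclic alkene and a ruthenium methylidene, ethylene being lost irreversibly. The closest known reaction type is the ring-closing metathesis of N-sulfonyl diallylamines, 2,5-disubstituted cases included, to N-sulfonyl-3-pyrrolines. The five-membered ring N1–C2–C3=C4–C5 is closed by joining the two internal vinyl carbons as the C3=C4 double bond, which is necessarily cis in the ring. No stereocentre is formed, and both the 2,5-cis and the 2,5-trans isomers of the mixture can close. The step needs cyclisation to outrun intermolecular metathesis and alkene migration towards nitrogen; the tertiary sulfonamide holds the two branched allyl arms close together and is too weakly basic to bind ruthenium, and dilution with escape of ethylene should secure the rest.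

Step 13
Reactants: 20 N-tosyl-3-pyrroline carbinol
Product: 21 1-[5-({[tert-butyl(diphenyl)silyl]oxy}methyl)-1-(4-methylbenzenesulfonyl)-2,5-dihydro-1H-pyrrol-2-yl]-16-methylheptadecan-1-one (diastereomer mixture)
Conditions: Dess–Martin periodinane, CH2Cl2, 0 °C to rt; aqueous NaHCO3/Na2S2O3 work-up
Reagents that add atoms: none
Why: Dess–Martin oxidation of the secondary carbinol by ligand exchange at hypervalent iodine gives the ketone under near-neutral conditions that leave the silyl ether, the ring alkene and the N-sulfonyl group intact; the carbinol stereocentre is removed.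

Step 14
Reactants: 21 N-tosyl-3-pyrrolinyl ketone
Product: 23 1-[5-({[tert-butyl(diphenyl)silyl]oxy}methyl)-1H-pyrrol-2-yl]-16-methylheptadecan-1-one, via 2H-pyrrole 22 (not isolated)
Conditions: DBU, THF, rt
Reagents that add atoms: none
Why: E1cB elimination followed by tautomerisation: C2–H is now α to the ketone, allylic and α to the sulfonamide nitrogen, so DBU removes it and the enolate expels p-toluenesulfinate from nitrogen to give the 2H-pyrrole, whose remaining C5–H then shifts to nitrogen to give the aromatic 1H-pyrrole, erasing the last stereocentres.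

Step 15
Reactants: 23 silyl-protected acylpyrrole
Product: 24 1-[5-(hydroxymethyl)-1H-pyrrol-2-yl]-16-methylheptadecan-1-one
Conditions: Bu4NF, AcOH, THF, 0 °C to rt
Reagents that add atoms: none
Why: Fluoride-induced cleavage of the Si–O bond, driven by the strong Si–F bond and buffered with acetic acid so that the acidic acylpyrrole N–H does not meet a strongly basic alkoxide, releases the primary alcohol of the target; no stereocentre is present.

**Compound list**

1 | 16-methylheptadecanoic acid | CC(C)CCCCCCCCCCCCCCC(=O)O | starting material
2 | 16-methylheptadecan-1-ol | CC(C)CCCCCCCCCCCCCCCO | intermediate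
3 | 16-methylheptadecanal | CC(C)CCCCCCCCCCCCCCC=O | intermediate
4 | allyl bromide | C=CCBr | starting material
5 | tetrahydrothiophene | C1CCSC1 | starting material
6 | 1-allyltetrahydrothiophenium bromide | C=CC[S+]1CCCC1.[Br-] | intermediate
7 | allyl sulfonium ylide, (thiolan-1-ium-1-yl)prop-2-en-1-ide | C=C[CH-][S+]1CCCC1 | intermediate (not isolated)
8 | 2-ethenyl-3-(15-methylhexadecyl)oxirane, racemic cis/trans mixture | CC(C)CCCCCCCCCCCCCCC1OC1C=C | intermediate
9 | p-toluenesulfonyl isocyanate | Cc1ccc(cc1)S(=O)(=O)N=C=O | starting material
10 | 4-ethenyl-5-(15-methylhexadecyl)-3-(4-methylbenzenesulfonyl)-1,3-oxazolidin-2-one, diastereomer mixture | CC(C)CCCCCCCCCCCCCCC1OC(=O)N(C1C=C)S(=O)(=O)c2ccc(C)cc2 | intermediate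
11 | methyl 19-methyl-3-[(4-methylbenzenesulfonyl)amino]icos-1-en-4-yl carbonate | CC(C)CCCCCCCCCCCCCCC(OC(=O)OC)C(C=C)NS(=O)(=O)c1ccc(C)cc1 | intermediate (not isolated)
12 | N-(4-hydroxy-19-methylicos-1-en-3-yl)-4-methylbenzenesulfonamide, diastereomer mixture | CC(C)CCCCCCCCCCCCCCC(O)C(C=C)NS(=O)(=O)c1ccc(C)cc1 | intermediate
13 | 4-methyl-N-{19-methyl-4-[(triethylsilyl)oxy]icos-1-en-3-yl}benzenesulfonamide, diastereomer mixture | CC(C)CCCCCCCCCCCCCCC(O[Si](CC)(CC)CC)C(C=C)NS(=O)(=O)c1ccc(C)cc1 | intermediate
14 | 3-butene-1,2-diol, racemic | C=CC(O)CO | starting material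
15 | 1-{[tert-butyl(diphenyl)silyl]oxy}but-3-en-2-ol, racemic | C=CC(O)CO[Si](c1ccccc1)(c1ccccc1)C(C)(C)C | intermediate
16 | 1-{[tert-butyl(diphenyl)silyl]oxy}but-3-en-2-yl methyl carbonate, racemic | C=CC(OC(=O)OC)CO[Si](c1ccccc1)(c1ccccc1)C(C)(C)C | intermediate
17 | lithium salt of sulfonamide 13 | CC(C)CCCCCCCCCCCCCCC(O[Si](CC)(CC)CC)C(C=C)[N-]S(=O)(=O)c1ccc(C)cc1.[Li+] | intermediate (not isolated)
18 | N-(1-{[tert-butyl(diphenyl)silyl]oxy}but-3-en-2-yl)-4-methyl-N-{19-methyl-4-[(triethylsilyl)oxy]icos-1-en-3-yl}benzenesulfonamide, diastereomer mixture | CC(C)CCCCCCCCCCCCCCC(O[Si](CC)(CC)CC)C(C=C)N(C(C=C)CO[Si](c1ccccc1)(c1ccccc1)C(C)(C)C)S(=O)(=O)c1ccc(C)cc1 | intermediate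
19 | N-(1-{[tert-butyl(diphenyl)silyl]oxy}but-3-en-2-yl)-N-(4-hydroxy-19-methylicos-1-en-3-yl)-4-methylbenzenesulfonamide, diastereomer mixture (metathesis precursor) | CC(C)CCCCCCCCCCCCCCC(O)C(C=C)N(C(C=C)CO[Si](c1ccccc1)(c1ccccc1)C(C)(C)C)S(=O)(=O)c1ccc(C)cc1 | intermediate
20 | 1-[5-({[tert-butyl(diphenyl)silyl]oxy}methyl)-1-(4-methylbenzenesulfonyl)-2,5-dihydro-1H-pyrrol-2-yl]-16-methylheptadecan-1-ol, diastereomer mixture | CC(C)CCCCCCCCCCCCCCC(O)C1C=CC(CO[Si](c2ccccc2)(c2ccccc2)C(C)(C)C)N1S(=O)(=O)c1ccc(C)cc1 | intermediate
21 | 1-[5-({[tert-butyl(diphenyl)silyl]oxy}methyl)-1-(4-methylbenzenesulfonyl)-2,5-dihydro-1H-pyrrol-2-yl]-16-methylheptadecan-1-one, diastereomer mixture | CC(C)CCCCCCCCCCCCCCC(=O)C1C=CC(CO[Si](c2ccccc2)(c2ccccc2)C(C)(C)C)N1S(=O)(=O)c1ccc(C)cc1 | intermediate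
22 | 1-[2-({[tert-butyl(diphenyl)silyl]oxy}methyl)-2H-pyrrol-5-yl]-16-methylheptadecan-1-one, racemic | CC(C)CCCCCCCCCCCCCCC(=O)C1=NC(CO[Si](c2ccccc2)(c2ccccc2)C(C)(C)C)C=C1 | intermediate (not isolated)
23 | 1-[5-({[tert-butyl(diphenyl)silyl]oxy}methyl)-1H-pyrrol-2-yl]-16-methylheptadecan-1-one | CC(C)CCCCCCCCCCCCCCC(=O)c1ccc(CO[Si](c2ccccc2)(c2ccccc2)C(C)(C)C)[nH]1 | intermediate
24 | 1-[5-(hydroxymethyl)-1H-pyrrol-2-yl]-16-methylheptadecan-1-one | CC(C)CCCCCCCCCCCCCCC(=O)c1ccc(CO)[nH]1 | target

**Step count**

Total: 15 steps. Longest linear sequence: 12 steps (steps 1, 2, 4, 5, 6, 7, 10, 11, 12, 13, 14, 15, from acid 1).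

**Steps most likely to fail**

Step 10. The lithium sulfonamide of 13 is branched at the α- and β-carbons, so substitution at the rhodium enyl complex may be slow. The allyl intermediate could then isomerise and be attacked at its terminal carbon, or the carbonate could be lost by elimination. The fallback replaces the carbonate by a vinyl epoxide. Sulfonamide 13 and butadiene monoxide are combined with Pd2(dba)3·CHCl3 and the racemic trans-1,2-diaminocyclohexane bis(2-diphenylphosphinobenzamide) ligand in CH2Cl2 at rt. The hydrogen-bonded alkoxide/sulfonamide ion pair should direct nitrogen to the internal allyl terminus and give the primary alcohol N-(1-hydroxybut-3-en-2-yl)-4-methyl-N-{19-methyl-4-[(triethylsilyl)oxy]icos-1-en-3-yl}benzenesulfonamide F1. Silylation of F1 with TBDPSCl and imidazole returns to the route at 18.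

Step 12. Ring closure between two α-branched allyl arms may be slow. Decomposition of the catalyst to ruthenium hydride species could then move a double bond into conjugation with nitrogen, or intermolecular metathesis could compete. Coordination of the free hydroxyl to ruthenium would aggravate both. The fallback closes the ring one stage earlier, on the fully silylated diene 18, which has no free hydroxyl. With the same ruthenium carbene in dilute CH2Cl2 this should give the silyl-protected pyrroline 1-{[tert-butyl(diphenyl)silyl]oxy}methyl-5-{16-methyl-1-[(triethylsilyl)oxy]heptadecyl}-1-(4-methylbenzenesulfonyl)-2,5-dihydro-1H-pyrrole F2. PPTS in methanol then removes the triethylsilyl group from F2 and returns to the route at 20.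

Step 4. The basic ylide may enolise aldehyde 3 and cause self-condensation, or may decompose before it adds to the carbonyl group. The fallback builds the epoxide from an alkene. Aldehyde 3 is treated with the ylide from allyltriphenylphosphonium bromide and n-BuLi (Wittig reaction, THF, −78 °C to rt), which should give 19-methylicosa-1,3-diene F3 as an E/Z mixture. One equivalent of mCPBA in CH2Cl2 at 0 °C should epoxidise the more electron-rich internal double bond of F3 and return to the route at 8.

**Further compounds**

F1 | step 10 | N-(1-hydroxybut-3-en-2-yl)-4-methyl-N-{19-methyl-4-[(triethylsilyl)oxy]icos-1-en-3-yl}benzenesulfonamide, diastereomer mixture | CC(C)CCCCCCCCCCCCCCC(O[Si](CC)(CC)CC)C(C=C)N(C(C=C)CO)S(=O)(=O)c1ccc(C)cc1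
F2 | step 12 | 1-{[tert-butyl(diphenyl)silyl]oxy}methyl-5-{16-methyl-1-[(triethylsilyl)oxy]heptadecyl}-1-(4-methylbenzenesulfonyl)-2,5-dihydro-1H-pyrrole, diastereomer mixture | CC(C)CCCCCCCCCCCCCCC(O[Si](CC)(CC)CC)C1C=CC(CO[Si](c2ccccc2)(c2ccccc2)C(C)(C)C)N1S(=O)(=O)c1ccc(C)cc1
F3 | step 4 | 19-methylicosa-1,3-diene, E/Z mixture | CC(C)CCCCCCCCCCCCCCC=CC=C
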